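Count target in moles per litre. At 8.00 h the theta run held 0.240 M and the zeta run 0.205 M, though zeta was charged 1.64 times as heavily.

| flask | solid substrate | gas phase | remark | time |
|---|---|---|---|---|
| theta | 1.1 M | 42 mM (held) | run made earlier |  |
| zeta | 1.8 M | 42 mM (held) | run made earlier |  |
| flask | 0.80 M | 42 mM (held) |  | 12 h |

| theta: time / h | theta: target / % | zeta: time / h | zeta: target / % |
|---|---|---|---|
| 0.500 | 0 | 0.500 | 1.1 |
| 0.833 | 1.7 | 0.833 | 1.4 |
| 1.33 | 2.8 | 1.33 | 1.0 |
| 2.00 | 1.9 | 2.00 | 2.7 |
| 3.00 | 6.1 | 3.00 | 5.0 |
| 5.00 | 12.0 | 5.00 | 9.3 |
| 8.00 | 21.8 | 8.00 | 11.4 |

(readings scatter by 1 percentage point)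

- solid substrate is a solid; its amount is given per volume of the solution
- at the start none of the gas phase is in solution
- at the start none of the solid substrate is in solution

1. target at 12 h, in percent of the solid substrate charged
2. the change that raises the amount of target at 12 h, in percent of the solid substrate charged most ("none" if none brings more than 2 percentage points) (grey / ochre / red / violet / none)
3. amount of target at 12 h, in percent of the solid substrate charged, after grey

- grey: doubling the saturation concentration of gas phase, all else as stated
- ochre: doubling the solubility of the solid substrate, all else as stated
- red: doubling the transfer coefficient of the gas phase, all else as stated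
- violet: doubling the dissolution coefficient of the solid substrate, all else as stated

So read the two runs as one rate, not as two yields. Averaged over both runs, target formed at 0.0174 M h⁻¹ up to 2.00 h. Up to 5.00 h the average is 0.0299 M h⁻¹, higher by a factor of 1.72. Up to 8.00 h it is 0.0278 M h⁻¹, a factor of 0.930 on the one before. Treat that small fall as a reading, not as a proven slowing.

Pool the averages of each run up to 5.00 h and up to 8.00 h into one zero-order rate, 0.0289 M h⁻¹. Now divide the charge by it. This charge clock, the time that rate needs to turn a whole charge into target, is 27.7 h for the flask. The 12 h of the flask are 43.3% of that clock, and I take that share as the yield. The readings stop at 21.8% of a charge, in theta, so the rate beyond that stands unread.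

The forecast differs from my figure: it says 40%, picks grey and expects 73% after it, holding that “the rate is essentially zero order in charged solid”.

The flask gives 46.1% of target at 12 h; grey is the best change, reaching 62.2%, a gain of 16 percentage points.

    gas phase ⇌ dissolved gas, rate k1*(csat - [dissolved gas]) (kL = 250 h⁻¹)
    starting material + dissolved gas → target (k = 39.0 M⁻¹ h⁻¹)
    starting material → side product (k = 0.510 h⁻¹)
    starting material ⇌ dormant form (K = 13.0, k = 1.80 h⁻¹)
    solid substrate ⇌ starting material, rate k5*(cs5 - [starting material]) while solid is left; crystals form when [starting material] > cs5 (solubility = 0.370 M, k = 0.170 h⁻¹)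

The red change adds 0.037 points to the flask, where dissolved gas stood at 99.7% of saturation at 6.00 h. Put the clock on the neighbour charged with 0.32 M: it reads 11.1 h, shorter than the 12 h allowed, yet that neighbour holds 58.0% target at 12 h, with 0.82% of its charge still there.

The readings come from a simulation with made-up constants, and the scatter is random.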